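**Retrosynthetic overview**
1. Building blocks: 2,4,6-trihydroxyacetophenone 1 (ring A bought intact, C-methylated twice to ketone 2) and hexacosanoic acid 3 (C26, activated as acid chloride 4).
2. Key C–C disconnection: C2–C3 of the chromone, made by joining the methyl-ketone enolate carbon of 2 to the acyl carbon of 4 (β-diketone 5).
3. Key C–O disconnection: O1–C2, closed last by acid cyclodehydration of 5 to target 6.
4. Ring order: benzene ring A is pre-formed; pyranone ring C is formed in the final step; no protecting groups.

Assumption: the target has no stereocentre and no stereogenic double bond (it is achiral), so no stereocontrol is needed; the side chain is read as unbranched pentacosyl (C25), which makes hexacosanoic acid the correct C26 partner.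

**Route**

Step 1
Reactants: 1 1-(2,4,6-trihydroxyphenyl)ethan-1-one
Product: 2 1-(2,4,6-trihydroxy-3,5-dimethylphenyl)ethan-1-one
Conditions: NaOMe (2.5 equiv), MeI (2.1 equiv), MeOH, 0 °C → 65 °C
Reagents that add atoms: iodomethane (CI)
Why: The ambident phloroglucinol-type phenoxide reacts with MeI at carbon in protic solvent (nuclear C-methylation) at the only two free ring positions, and limiting MeI to about two equivalents holds back gem-dimethylation; no stereocentre is formed.

Step 2
Reactants: 3 hexacosanoic acid
Product: 4 hexacosanoyl chloride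
Conditions: (COCl)2 (1.5 equiv), DMF (cat.), CH2Cl2, rt → 40 °C; evaporate, use crude
Reagents that add atoms: oxalyl chloride (ClC(=O)C(=O)Cl)
Why: DMF-catalysed (Vilsmeier-type) conversion of a carboxylic acid into its acid chloride is driven by irreversible loss of CO, CO2 and HCl, and the saturated chain is inert.

Step 3
Reactants: 2 1-(2,4,6-trihydroxy-3,5-dimethylphenyl)ethan-1-one; 4 hexacosanoyl chloride
Product: 6 5,7-dihydroxy-6,8-dimethyl-2-pentacosyl-4H-chromen-4-one, via β-diketone 5 (not isolated)
Conditions: LiN(SiMe3)2 (5.2 equiv), THF, −78 → −10 °C; 4 (1.0 equiv) in THF, −78 °C → rt; then conc. HCl (excess), MeOH, 65 °C, same pot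
Reagents that add atoms: none
Why: The fully deprotonated ketone (three phenoxides plus the lithium enolate) is acylated at the enolate carbon (polyanion variant of the Claisen/Baker–Venkataraman acylation) to give β-diketone 5, and acid then closes either of the two equivalent ortho-hydroxyls onto the chain carbonyl and dehydrates to the aromatic 4-pyranone (cyclodehydration), so one regioisomer forms and no stereocentre arises.

**Compound list**
1 | 1-(2,4,6-trihydroxyphenyl)ethan-1-one (2,4,6-trihydroxyacetophenone) | CC(=O)c1c(O)cc(O)cc1O | starting material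
2 | 1-(2,4,6-trihydroxy-3,5-dimethylphenyl)ethan-1-one | CC(=O)c1c(O)c(C)c(O)c(C)c1O | intermediate
3 | hexacosanoic acid | CCCCCCCCCCCCCCCCCCCCCCCCCC(=O)O | starting material
4 | hexacosanoyl chloride | CCCCCCCCCCCCCCCCCCCCCCCCCC(=O)Cl | intermediate
5 | 1-(2,4,6-trihydroxy-3,5-dimethylphenyl)octacosane-1,3-dione | CCCCCCCCCCCCCCCCCCCCCCCCCC(=O)CC(=O)c1c(O)c(C)c(O)c(C)c1O | intermediate
6 | 5,7-dihydroxy-6,8-dimethyl-2-pentacosyl-4H-chromen-4-one | CCCCCCCCCCCCCCCCCCCCCCCCCc1cc(=O)c2c(O)c(C)c(O)c(C)c2o1 | target

**Totals**
Total step count: 3. Longest linear sequence: 2 steps (1 → 2 → 6, or 3 → 4 → 6).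

**Steps most likely to fail and their fallbacks**

Step 3 (most at risk). The tetralithium polyanion may be poorly soluble, O-acylation may compete, and free amide base may consume the enolisable acid chloride. The fallback sets out from 2 and comes back at 6. Compound 2 is protected on two hydroxyls (MOMCl, iPr2NEt, CH2Cl2), which leaves only the chelated ortho-hydroxyl free and gives 1-[2-hydroxy-4,6-bis(methoxymethoxy)-3,5-dimethylphenyl]ethan-1-one F1. Its sodium phenoxide (NaH, THF, 0 °C) is O-acylated by 4 to give 2-acetyl-3,5-bis(methoxymethoxy)-4,6-dimethylphenyl hexacosanoate F2. KOtBu in THF then brings about the intramolecular Baker–Venkataraman 1,5-acyl shift to 1-[2-hydroxy-4,6-bis(methoxymethoxy)-3,5-dimethylphenyl]octacosane-1,3-dione F3. HCl in MeOH/THF at reflux removes both methoxymethyl groups and cyclodehydrates to 6.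

Step 1. The C-methylation can give mixtures of mono-, di- and gem-dimethylated (dearomatised) products and some O-methyl ether. The fallback sets out from 1 and comes back at 2. A double Mannich aminomethylation (aqueous formaldehyde, morpholine, EtOH, rt) at the two free ring positions gives 1-[2,4,6-trihydroxy-3,5-bis(morpholin-4-ylmethyl)phenyl]ethan-1-one F4. Hydrogenolysis of the two benzylic C–N bonds (H2, Pd/C, EtOH, 60 °C) then gives 2. Each position can only be substituted once this way, so over-alkylation is excluded.

Step 2. The waxy acid dissolves poorly, so conversion may be incomplete, and the crude acid chloride is moisture-sensitive. The fallback sets out from 3 and comes back at 5. Acid 3 is activated by 1,1'-carbonyldiimidazole (THF, 50 °C) as the isolable 1-(1H-imidazol-1-yl)hexacosan-1-one F5. F5 is added in place of 4 to the polyanion of 2 (LiN(SiMe3)2, THF), where C-acylation of the enolate gives 5, which is cyclised by acid in the same pot as in step 3.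

**Further compounds**
F1 | step 3 | 1-[2-hydroxy-4,6-bis(methoxymethoxy)-3,5-dimethylphenyl]ethan-1-one | CC(=O)c1c(O)c(C)c(OCOC)c(C)c1OCOC
F2 | step 3 | 2-acetyl-3,5-bis(methoxymethoxy)-4,6-dimethylphenyl hexacosanoate | CCCCCCCCCCCCCCCCCCCCCCCCCC(=O)Oc1c(C)c(OCOC)c(C)c(OCOC)c1C(C)=O
F3 | step 3 | 1-[2-hydroxy-4,6-bis(methoxymethoxy)-3,5-dimethylphenyl]octacosane-1,3-dione | CCCCCCCCCCCCCCCCCCCCCCCCCC(=O)CC(=O)c1c(O)c(C)c(OCOC)c(C)c1OCOC
F4 | step 1 | 1-[2,4,6-trihydroxy-3,5-bis(morpholin-4-ylmethyl)phenyl]ethan-1-one | CC(=O)c1c(O)c(CN2CCOCC2)c(O)c(CN2CCOCC2)c1O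
F5 | step 2 | 1-(1H-imidazol-1-yl)hexacosan-1-one | CCCCCCCCCCCCCCCCCCCCCCCCCC(=O)n1ccnc1
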